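Readings and results were generated by integration with constants of no real substance, noise included.

The pitfall with readings that stay flat from first to last, as Friday's and Thursday's do within their scatter, is fitting rate constants to them, since they hold amounts and no clock.

| flask | substrate | first nucleophile | second nucleophile | remark | time |
|---|---|---|---|---|---|
| Friday's | 0.0050 M | 0.011 M | 7 mM | run made earlier |  |
| Thursday's | 0.020 M | 0.011 M | 7 mM | run made earlier |  |
| flask | 0.010 M | 0.0110 M | 7.00 mM |  | 15 min |

| run | time / min | other capture product / % | target / % |
|---|---|---|---|
| Friday's | 1.00 | 54.5 | 12.4 |
| Friday's | 2.00 | 55.6 | 12.4 |
| Friday's | 5.00 | 54.4 | 13.4 |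
| Friday's | 12.0 | 54.9 | 12.6 |
| Thursday's | 1.50 | 34.6 | 16.2 |
| Thursday's | 4.00 | 33.4 | 16.7 |
| Thursday's | 8.00 | 33.6 | 16.3 |
| Thursday's | 12.0 | 33.2 | 16.0 |

(readings scatter by 0.5 percentage points)

- share of other capture product in other capture product plus target at 0.40 s
- share of other capture product in other capture product plus target at 20 s
- share of other capture product in other capture product plus target at 15 min
- which of other capture product and target there is more of at 15 min

- the earlier runs were read with a standard deviation of 0.5 percentage points
- a reading or a percentage of target counts all its forms, free or not

I therefore take each run's mean as its finished state and commit myself at 15 min; the earlier times precede every reading. Friday's run reads other capture product 54.8 % and target 12.7 %, a share of 81.2 %. Thursday's reads 33.7 % and 16.3 %, a share of 67.4 %. The flask's substrate charge lies between theirs, so these are my first upper and lower bounds.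

To tighten them, I assume both nucleophiles compete for one species, with an unseen route taking the missing substrate. I carry the progress, the natural logarithm of first nucleophile charged over first nucleophile charged less target formed: 0.0595 on Friday, 0.351 on Thursday. The same logarithm for the second nucleophile, divided by progress, is my reading of an apparent selectivity factor: 8.36 and 9.37, mean 8.87. On this picture, substrate spent bends downward against progress, so progress bends upward against charge. The flask's progress should therefore lie above the line from zero through Friday, 0.119, and below the chord from Friday to Thursday, 0.157, within the scatter of the readings. These give shares of 78.7 % and 76.7 %, so I expect other capture product to lead in the flask.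

The forecast gives 81 %, 77.5 % and 77.4 % at the asked times, with other capture product ahead, judging “20 s is probably near final”; its last share stands inside my bracket.

The simulation gives 76.5 %, 77.4 % and 77.4 %, the last inside the bracket, with other capture product at 48.1 % and target at 14.1 %, crystals included.

    substrate → intermediate (k = 0.210 s⁻¹)
    first nucleophile + intermediate → target (k = 19000 M⁻¹ s⁻¹)
    second nucleophile + intermediate → other capture product (k = 95000 M⁻¹ s⁻¹)
    intermediate → solvolysis product (k = 310 s⁻¹)
    first nucleophile ⇌ dormant form (K = 1.20, k = 0.250 s⁻¹)
    crystals ⇌ target, rate k6*(cs6 - [target]) while solid is left; crystals form when [target] > cs6 (solubility = 1.20 mM, k = 77.0 s⁻¹)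

A further flask charged with 0.040 M of substrate lies beyond Thursday's charge, so on the same picture the prolonged chord should run beneath its progress, giving a floor of 0.741. At that floor I reckon 6.99 mM of other capture product and 5.76 mM of target, which puts my ceiling on that flask's share at 54.8 %. That flask stores a share of 52.5 %, with target at 15.8 %.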